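**Retrosynthetic overview**
1. Numbering follows the spiro[5.5]undecane name. Ring A is C1(=O)–C2(Me)=C3(OMe)–C4(Me2)–C5(=O)–C6(spiro); ring B is C6–C7–C8=C9–C10–C11(iPr). Target 22 ⇒ spiro-trione 21 by methylation of O3.
2. Ring A of 21 ⇒ ring-B ester 13 (brings C6 and C1) plus acid chloride 18 (brings C5, C4, C3, C2). C5–C6 forms by enolate acylation, then C1–C2 by Dieckmann closure in the same flask. This formal 2 + 4 spiroannulation is modelled on the chain extension and Claisen cyclisation of poly-β-carbonyl chains.
3. Enabling feature: in ring A the carbonyl-level carbons C1, C3, C5 alternate with C2, C4, C6, and C4 and C6 carry no hydrogen. The spiro atom C6 is therefore the α-carbon of a ring-B carboxylate. After its acylation only C2 can be enolised, so the single anionic charge can only travel C6 → C2 → O1/O3.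
4. Ring B ⇒ ring-closing metathesis (C8=C9) of triene 11 ⇐ malonate 9 plus allylic bromide 5. C11 comes from an organocatalytic Michael addition of 7 to 6.
5. Order of ring closure: ring B (step 6), then ring A (step 10).

Key step: step 10

Remark: 21 is drawn as its C3 enol tautomer. Ester 13 is carried as a mixture of C1 epimers, because this centre is planarised in step 10.

Step 1
Reactants: 1 5-bromo-2-methylpent-2-ene; 2 prop-2-yn-1-ol
Product: 4 6-methyl-2-methylidenehept-5-en-1-ol, via homoprenylmagnesium bromide 3 (not isolated)
Conditions: Mg, THF, reflux; then 2 (0.4 equiv), CuI (10 mol %), Et2O/THF, −10 °C → rt; H2O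
Reagents that add atoms: none
Why: CuI-catalysed carbomagnesiation of propargyl alcohol, in which the magnesium alkoxide directs the alkyl group to the internal alkyne carbon, so protonolysis should give the 2-substituted allylic alcohol; no stereocentre is formed.

Step 2
Reactants: 4 6-methyl-2-methylidenehept-5-en-1-ol
Product: 5 2-(bromomethyl)-6-methylhepta-1,5-diene
Conditions: CBr4, PPh3, CH2Cl2, 0 °C
Reagents that add atoms: carbon tetrabromide BrC(Br)(Br)Br
Why: Appel bromination of a primary allylic alcohol under neutral conditions; an allylic shift would give the same constitution.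

Step 3
Reactants: 6 (2E)-4-methylpent-2-enal; 7 dimethyl propanedioate
Product: 8 dimethyl 2-[(3S)-2-methyl-5-oxopentan-3-yl]propanedioate
Conditions: (S)-2-{bis[3,5-bis(trifluoromethyl)phenyl][(trimethylsilyl)oxy]methyl}pyrrolidine (10 mol %), PhCO2H (10 mol %), EtOH, 0 °C → rt
Reagents that add atoms: none
Why: Iminium-catalysed asymmetric Michael addition, in which the diaryl(silyloxy)methyl group of the (S)-catalyst shields one face of the (E)-s-trans iminium ion of 6, so the malonate should add to the open face and set the future C11 as S.

Step 4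
Reactants: 8 dimethyl 2-[(3S)-2-methyl-5-oxopentan-3-yl]propanedioate
Product: 9 dimethyl 2-[(3S)-2-methylhex-5-en-3-yl]propanedioate
Conditions: MePPh3Br, KOtBu, THF, −78 → 0 °C
Reagents that add atoms: methyltriphenylphosphonium bromide C[P+](c1ccccc1)(c1ccccc1)c1ccccc1.[Br-]
Why: Wittig methylenation of the aldehyde at low temperature; the esters are inert to the ylide, and the stereocentre, which is β to the aldehyde, is not touched.

Step 5
Reactants: 9 dimethyl 2-[(3S)-2-methylhex-5-en-3-yl]propanedioate; 5 2-(bromomethyl)-6-methylhepta-1,5-diene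
Product: 11 dimethyl 2-[(3S)-2-methylhex-5-en-3-yl]-2-(6-methyl-2-methylidenehept-5-en-1-yl)propanedioate, via sodium enolate 10 (not isolated)
Conditions: NaH, THF/DMF, 0 °C; then 5, 0 → 50 °C
Reagents that add atoms: none
Why: Malonic ester alkylation (SN2) of the sodium enolate with a reactive allylic bromide builds the fully substituted future C6, which is not yet stereogenic because it carries two identical ester groups.

Step 6
Reactants: 11 dimethyl 2-[(3S)-2-methylhex-5-en-3-yl]-2-(6-methyl-2-methylidenehept-5-en-1-yl)propanedioate
Product: 12 dimethyl (6S)-3-(4-methylpent-3-en-1-yl)-6-(propan-2-yl)cyclohex-3-ene-1,1-dicarboxylate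
Conditions: second-generation Grubbs catalyst (3 mol %), CH2Cl2, 40 °C
Reagents that add atoms: none
Why: Ring-closing metathesis between the monosubstituted and the 1,1-disubstituted alkene closes ring B as a trisubstituted cyclohexene, helped by the gem-diester effect, while the trisubstituted side-chain alkene is too hindered to compete.

Step 7
Reactants: 12 dimethyl (6S)-3-(4-methylpent-3-en-1-yl)-6-(propan-2-yl)cyclohex-3-ene-1,1-dicarboxylate
Product: 13 methyl (6S)-3-(4-methylpent-3-en-1-yl)-6-(propan-2-yl)cyclohex-3-ene-1-carboxylate (C1 epimers)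
Conditions: LiCl, H2O, DMSO, 160 °C
Reagents that add atoms: none
Why: Krapcho dealkoxycarbonylation removes one ester under neutral salt conditions that leave both alkenes and C6 of 13 (future C11) untouched; the C1 epimer ratio does not matter.

Step 8
Reactants: 14 tert-butyl 2-methylpropanoate; 15 propanoyl chloride
Product: 17 tert-butyl 2,2-dimethyl-3-oxopentanoate, via lithium enolate 16 (not isolated)
Conditions: LDA, THF, −78 °C; then 15, −78 → 0 °C
Reagents that add atoms: none
Why: Crossed Claisen acylation of a preformed lithium ester enolate with an acid chloride, which is C-selective and cannot react further at the now quaternary α-carbon.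

Step 9
Reactants: 17 tert-butyl 2,2-dimethyl-3-oxopentanoate
Product: 18 2,2-dimethyl-3-oxopentanoyl chloride
Conditions: SOCl2, CH2Cl2, rt; evaporate, use crude
Reagents that add atoms: thionyl chloride ClS(Cl)=O
Why: Known direct conversion of a tert-butyl ester into the acid chloride with SOCl2 (acid-promoted loss of the tert-butyl group, then chlorination), which avoids isolating the decarboxylation-prone β-keto acid.

Step 10
Reactants: 13 methyl (6S)-3-(4-methylpent-3-en-1-yl)-6-(propan-2-yl)cyclohex-3-ene-1-carboxylate; 18 2,2-dimethyl-3-oxopentanoyl chloride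
Product: 21 (6R,11S)-3-hydroxy-2,4,4-trimethyl-8-(4-methylpent-3-en-1-yl)-11-(propan-2-yl)spiro[5.5]undeca-2,8-diene-1,5-dione, via lithium enolate 19 (not isolated), via tricarbonyl ester 20 (not isolated)
Conditions: LDA, THF, −78 °C; 18, −78 → −20 °C; LiHMDS (2.2 equiv), −78 °C → rt; 1 M HCl
Reagents that add atoms: none
Why: LDA removes the only acidic hydrogen of 13 (the ester α-hydrogen on the future C6) and the lithium enolate 19 is C-acylated by the acid chloride carbon of 18 (future C5), which forms C5–C6 and makes the spiro atom quaternary; in 20 both C4 and C6 are then quaternary, so LiHMDS can enolise only the C2 methylene of the ethyl ketone, and this enolate attacks the ester carbonyl (future C1), expels methoxide and forms C1–C2. The closest known reaction types are the crossed Claisen acylation of lithium ester enolates with acid chlorides to α,α-disubstituted β-keto esters and the Dieckmann-type cyclisation of 2,2,4,4-tetraalkyl-3,5-dioxo esters to cyclohexane-1,3,5-triones, and the sequence copies the chain extension and Claisen ring closure by which poly-β-carbonyl chains give phloroglucinol-type rings. Ring A is closed in a 6-(enolendo)-exo-trig mode. C6 is the only new stereocentre that persists and it is set in the acylation: A(1,3) strain with the exocyclic enolate pushes the C11 isopropyl group into a pseudoaxial position, so 18 should approach from the opposite face, which places C5 trans and the ester carbon C1 cis to the isopropyl group as in 22, while C2 is lost by enolisation. The step needs C- rather than O-acylation, attack at the acyl chloride and not at the ketone of 18, and acylation faster than proton transfer from the C2 methylene; these rest on the known C-selectivity of lithium ester enolates, on the much higher electrophilicity of the acyl chloride at −78 °C and on the absence of an α-hydrogen (no ketene path) in 18. O-closure to an enol lactone would be reversed by the liberated methoxide, whereas deprotonation of the acidic C2–H of 21 is the thermodynamic sink that drives the cascade.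

Step 11
Reactants: 21 (6R,11S)-3-hydroxy-2,4,4-trimethyl-8-(4-methylpent-3-en-1-yl)-11-(propan-2-yl)spiro[5.5]undeca-2,8-diene-1,5-dione
Product: 22 (6R,11S)-3-methoxy-2,4,4-trimethyl-8-(4-methylpent-3-en-1-yl)-11-(propan-2-yl)spiro[5.5]undeca-2,8-diene-1,5-dione
Conditions: Me2SO4, K2CO3, acetone, rt
Reagents that add atoms: dimethyl sulfate COS(=O)(=O)OC
Why: O-alkylation of the vinylogous acid with a hard electrophile; O3 is flanked only by the C4 gem-dimethyl group, whereas O1 lies next to the spiro atom C6 and on the side of the C11 isopropyl group, so methylation should favour O3, and no stereocentre is touched.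

**Compound list**
1 | 5-bromo-2-methylpent-2-ene | CC(C)=CCCBr | starting material
2 | prop-2-yn-1-ol | C#CCO | starting material
3 | (4-methylpent-3-en-1-yl)magnesium bromide | CC(C)=CCC[Mg]Br | intermediate
4 | 6-methyl-2-methylidenehept-5-en-1-ol | C=C(CO)CCC=C(C)C | intermediate
5 | 2-(bromomethyl)-6-methylhepta-1,5-diene | C=C(CBr)CCC=C(C)C | intermediate
6 | (2E)-4-methylpent-2-enal | CC(C)/C=C/C=O | starting material
7 | dimethyl propanedioate | COC(=O)CC(=O)OC | starting material
8 | dimethyl 2-[(3S)-2-methyl-5-oxopentan-3-yl]propanedioate | O=CC[C@@H](C(C)C)C(C(=O)OC)C(=O)OC | intermediate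
9 | dimethyl 2-[(3S)-2-methylhex-5-en-3-yl]propanedioate | C=CC[C@@H](C(C)C)C(C(=O)OC)C(=O)OC | intermediate
10 | sodium enolate of 9 | C=CC[C@@H](C(C)C)C(C(=O)OC)=C(OC)O[Na] | intermediate
11 | dimethyl 2-[(3S)-2-methylhex-5-en-3-yl]-2-(6-methyl-2-methylidenehept-5-en-1-yl)propanedioate | C=CC[C@@H](C(C)C)C(CC(=C)CCC=C(C)C)(C(=O)OC)C(=O)OC | intermediate
12 | dimethyl (6S)-3-(4-methylpent-3-en-1-yl)-6-(propan-2-yl)cyclohex-3-ene-1,1-dicarboxylate | COC(=O)C1(C(=O)OC)CC(CCC=C(C)C)=CC[C@H]1C(C)C | intermediate
13 | methyl (6S)-3-(4-methylpent-3-en-1-yl)-6-(propan-2-yl)cyclohex-3-ene-1-carboxylate (C1 epimers) | COC(=O)C1CC(CCC=C(C)C)=CC[C@H]1C(C)C | intermediate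
14 | tert-butyl 2-methylpropanoate | CC(C)C(=O)OC(C)(C)C | starting material
15 | propanoyl chloride | CCC(=O)Cl | starting material
16 | lithium enolate of 14 | CC(C)=C(O[Li])OC(C)(C)C | intermediate
17 | tert-butyl 2,2-dimethyl-3-oxopentanoate | CCC(=O)C(C)(C)C(=O)OC(C)(C)C | intermediate
18 | 2,2-dimethyl-3-oxopentanoyl chloride | CCC(=O)C(C)(C)C(=O)Cl | intermediate
19 | lithium enolate of 13 | COC(O[Li])=C1CC(CCC=C(C)C)=CC[C@H]1C(C)C | intermediate
20 | methyl (1S,6S)-1-(2,2-dimethyl-3-oxopentanoyl)-3-(4-methylpent-3-en-1-yl)-6-(propan-2-yl)cyclohex-3-ene-1-carboxylate | COC(=O)[C@]1(CC(CCC=C(C)C)=CC[C@H]1C(C)C)C(=O)C(C)(C)C(=O)CC | intermediate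
21 | (6R,11S)-3-hydroxy-2,4,4-trimethyl-8-(4-methylpent-3-en-1-yl)-11-(propan-2-yl)spiro[5.5]undeca-2,8-diene-1,5-dione (enol form of the 1,3,5-trione) | OC1=C(C)C(=O)[C@]2(CC(CCC=C(C)C)=CC[C@H]2C(C)C)C(=O)C1(C)C | intermediate
22 | (6R,11S)-3-methoxy-2,4,4-trimethyl-8-(4-methylpent-3-en-1-yl)-11-(propan-2-yl)spiro[5.5]undeca-2,8-diene-1,5-dione | COC1=C(C)C(=O)[C@]2(CC(CCC=C(C)C)=CC[C@H]2C(C)C)C(=O)C1(C)C | target

**Total step count:** 11.

**Longest linear sequence:** 7 steps (6/7 → 22 through steps 3, 4, 5, 6, 7, 10, 11; the branch from 1 through steps 1, 2, 5, 6, 7, 10, 11 has the same length).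

**Steps most likely to fail**

Step 10. The intermolecular acylation joins two very hindered carbons. It may be outrun by O-acylation of the enolate or by proton transfer from the ketone methylene of the acid chloride, which simply returns the ester.

The fallback uses an aldehyde instead of an acyl chloride as the C5 electrophile and runs the ring closure as a separate step. It goes from 13 back to 21.
- Enolate 19 is added at −78 °C to commercial 2,2-dimethyl-3-oxopentanal in an aldol addition. This has the same facial bias and a much smaller electrophile, and gives methyl (1S,6S)-1-(1-hydroxy-2,2-dimethyl-3-oxopentyl)-3-(4-methylpent-3-en-1-yl)-6-(propan-2-yl)cyclohex-3-ene-1-carboxylate F1 (carbinol epimers).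
- Dess–Martin oxidation gives 20 as an isolated compound.
- LiHMDS in THF then effects the Dieckmann closure to 21.

Step 11. The two enolate oxygens (O1 and O3) may be poorly discriminated, and C-methylation at C2 may compete.

The fallback replaces irreversible O-alkylation with reversible addition–elimination at carbon. It goes from 21 back to 22 and makes no new compound (F0).
- Acid-catalysed enol etherification is run with HC(OMe)3, MeOH and catalytic TsOH at 50 °C. Both modes of etherification interconvert under these conditions, so the less congested C3 enol ether should accumulate under thermodynamic control.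
- Any remaining material etherified at the other oxygen is hydrolysed with aqueous HCl/THF back to 21 and recycled.

Step 3. The conjugate addition to the β-branched aliphatic enal may be slow, and enantioselectivity may erode through reversible (retro-Michael) addition.

The fallback uses auxiliary control instead of catalyst control. It goes from 6 back to 13.
- Pinnick oxidation of 6 (NaClO2, NaH2PO4, 2-methylbut-2-ene) gives (2E)-4-methylpent-2-enoic acid F2.
- Its mixed pivalic anhydride acylates lithiated (R)-4-phenyl-1,3-oxazolidin-2-one to give (4R)-3-[(2E)-4-methylpent-2-enoyl]-4-phenyl-1,3-oxazolidin-2-one F3.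
- AllylMgBr/CuBr·SMe2 adds to the chelated s-cis enoyl imide from the face away from the phenyl group. This should give (4R)-4-phenyl-3-[(3R)-3-(propan-2-yl)hex-5-enoyl]-1,3-oxazolidin-2-one F4.
- MeOMgBr in MeOH releases methyl (3R)-3-(propan-2-yl)hex-5-enoate F5.
- LDA/DMPU and bromide 5 give methyl (3S)-2-(6-methyl-2-methylidenehept-5-en-1-yl)-3-(propan-2-yl)hex-5-enoate F6 (C2 epimers).
- Ring-closing metathesis with the second-generation Grubbs catalyst gives 13.

**Further compounds**
F1 | step 10 | methyl (1S,6S)-1-(1-hydroxy-2,2-dimethyl-3-oxopentyl)-3-(4-methylpent-3-en-1-yl)-6-(propan-2-yl)cyclohex-3-ene-1-carboxylate | COC(=O)[C@]1(CC(CCC=C(C)C)=CC[C@H]1C(C)C)C(O)C(C)(C)C(=O)CC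
F0 | step 11 | none | none
F2 | step 3 | (2E)-4-methylpent-2-enoic acid | CC(C)/C=C/C(=O)O
F3 | step 3 | (4R)-3-[(2E)-4-methylpent-2-enoyl]-4-phenyl-1,3-oxazolidin-2-one | CC(C)/C=C/C(=O)N1[C@H](c2ccccc2)COC1=O
F4 | step 3 | (4R)-4-phenyl-3-[(3R)-3-(propan-2-yl)hex-5-enoyl]-1,3-oxazolidin-2-one | C=CC[C@@H](C(C)C)CC(=O)N1[C@H](c2ccccc2)COC1=O
F5 | step 3 | methyl (3R)-3-(propan-2-yl)hex-5-enoate | C=CC[C@@H](C(C)C)CC(=O)OC
F6 | step 3 | methyl (3S)-2-(6-methyl-2-methylidenehept-5-en-1-yl)-3-(propan-2-yl)hex-5-enoate | C=CC[C@@H](C(C)C)C(CC(=C)CCC=C(C)C)C(=O)OC
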